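The numbers belong to no real substance, and the outcome is calculated.

Amounts come first: each set-up holds 0.150 M of partner for 0.10 M of starting material, with 0.0500 M of protic impurity in the mixture.

| setting | west | south | north | east |
|---|---|---|---|---|
| starting material | 0.10 M | 0.10 M | 0.10 M | 0.10 M |
| partner | 1.50 equiv | 1.50 equiv | 1.50 equiv | 1.50 equiv |
| second substrate | 1.00 equiv (fed, over 6.00 h) | 1.00 equiv | 1.00 equiv | 1.00 equiv |
| third substrate | 1.00 equiv | 1.00 equiv | 1.00 equiv | 1.00 equiv |
| protic impurity | 0.0500 M | 0.0500 M | 0.0500 M | 0.0500 M |
| time | 12 h |  | 12 h | 12 h |
| remark | all but second substrate at the start; second substrate goes in evenly over 6.00 h, the run ends at 12 h | a single well-mixed tank run continuously and read at steady state, 12 h in it on average | plug flow through a tube for 12 h, no back-mixing | a closed flask charged with all of it at once and left for 12 h |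

    starting material + partner → target (k1 = 0.82 M⁻¹ h⁻¹)
    second substrate + partner → second product (k2 = 0.51 M⁻¹ h⁻¹)
    third substrate + partner → third product (k3 = 0.97 M⁻¹ h⁻¹)
    partner + protic impurity → quenched reagent (k4 = 19 M⁻¹ h⁻¹)

- the stated concentrations are those of everything mixed, before any reaction; amounts are the same in each set-up
- the feed brings no volume worth counting
- run time (west): 12 h

1. the set-up with the highest amount of target at the outlet or at the end, in percent of the starting material put in ("none" if the first two lie within 2 percentage points) (west / south / north / east / none)
2. amount of target at the outlet or at the end, in percent of the starting material put in, west
3. amount of target at the outlet or at the end, in percent of the starting material put in, south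
4. amount of target at the outlet or at the end, in percent of the starting material put in, north
5. amount of target at the outlet or at the end, in percent of the starting material put in, east

We follow one partner molecule and add the processes one at a time, reckoning for the closed flask, east. With the main step by itself, the second-order integral with partner in excess gives target at 12 h:

target = 65.6%

Now add the impurity. At the start a partner molecule meets it rather than starting material with a chance of 92.1%, and partner's half-life against it, 0.73 h, is shorter than starting material's 5.6 h. So in our reckoning we write off 0.0500 M of partner, which leaves a partner budget of 0.100 M. With that budget the main step gives:

target = 49.6%

Now add the other substrates. Each budgeted molecule meets a fork, and at equal substrate concentrations its chance of ending in target is: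

35.7%

We call this the target share, in the usual term a selectivity. Holding the substrates at their charge, partner falls pseudo-first-order with constant 0.230 h⁻¹, so east at 12 h gives:

target = 33.4%

North should match east, since each slice of the tube is a closed flask for the same 12 h. At the start of west, with no second substrate yet fed, the share is 45.8%. The budget's half-life as reckoned for east, 3.01 h, is shorter than the feed time 6.00 h, so as an estimate we place west's share between the two and west above east. We commit to no number for the tank, south.

The forecast names west, with west 34.5% (33.3% to 35.7%), south 25.3%, and north and east 31.7%, below our 33.4%. Its ground for the winner: “Slowly dosing the second substrate keeps it from competing early”.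

The simulation puts west first: west 34.5%, south 25.3%, north 31.7%, east 31.7%. At 12.0 h west holds less second product, 0.0133 M, than east, 0.0211 M. A neighbour of west charged with 0.900 equiv of partner has a reckoned budget of 0.0400 M, so the target share and the share without second substrate give estimates for its target of 14.3% and 18.3%. That neighbour gives 15.5%.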